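**Plan**

1. Lactone numbering used below: O1, C2 (C=O), C3 (carries the epoxy-alkenyl arm), C4 (ring CH), C5 (ring carbon of the exocyclic alkene), exocyclic C6, methyl-bearing C7; the chain runs on to C16 at the cyclohexene.
2. Retrosynthetic cuts, in order: C4–C5 (ring closure), O1–C5 (enol ester of an iodo-dienoic acid and a pentaenyl boronate), C10–C11 (sp2–sp2), the ring–C16 alkyne bond; on the other half, the side-arm alkene next to the oxirane and the oxirane itself.
3. Forward: both six-membered rings come from one bought ketone through a common enol triflate; the oxirane is made by epoxidation; the halves are joined through O1–C5; the furanone ring is closed last by C4–C5 bond formation, and only desilylation follows.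
4. Stereochemistry: both carbinol centres come from (4R,6R)-actinol; the oxirane carbons from a Sharpless epoxidation (D-tartrate, reagent control); alkene geometries from the commercial (E)-enynol, syn-borylation, E-selective chromium and phosphonate olefinations; the (Z)-C5=C6 bond from the stereospecific course of the ring closure on an (E)-enol ester.
5. Enabling feature: C5 is the hydrogen-bearing, O1-substituted terminus of a 1-acyloxy-diene and C7 carries no hydrogen. Palladium-bound C4 adding 5-exo to C5 therefore leaves an allyl-palladium at C6 whose only β-hydrogen is on C5, and its loss creates the exocyclic C5=C6 bond of the furan-2(5H)-one ring.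

Key step: step 21

Assumption: compounds 1, 9, 17 and 20 are bought; the target is the free diol of the given SMILES (no acetyl group); TBS = tert-butyldimethylsilyl, pin = pinacolato.

**Route**

Step 1
Reactants: 1 (4R,6R)-4-hydroxy-2,2,6-trimethylcyclohexan-1-one
Product: 2 (4R,6R)-4-(TBS-oxy)-2,2,6-trimethylcyclohexan-1-one
Conditions: TBSCl, imidazole, DMF, rt
Reagents that add atoms: tert-butyldimethylsilyl chloride, CC(C)(C)[Si](C)(C)Cl
Why: Imidazole-promoted silyl ether formation at the only hydroxyl group should be clean and leaves both stereocentres untouched.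

Step 2
Reactants: 2 (4R,6R)-4-(TBS-oxy)-2,2,6-trimethylcyclohexan-1-one
Product: 4 (4R)-4-(TBS-oxy)-2,6,6-trimethylcyclohex-1-en-1-yl trifluoromethanesulfonate, via lithium enolate 3 (not isolated)
Conditions: LiN(iPr)2, THF, −78 °C; then PhNTf2, −78 °C to rt
Reagents that add atoms: N-phenylbis(trifluoromethanesulfonimide), O=S(=O)(N(c1ccccc1)S(=O)(=O)C(F)(F)F)C(F)(F)F
Why: Deprotonation can only occur at C6 because C2 is quaternary, and O-sulfonylation of the enolate (enol triflate formation) should give the tetrasubstituted triflate with the C4 carbinol configuration retained (the C6 centre is erased on purpose).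

Step 3
Reactants: 4 (4R)-4-(TBS-oxy)-2,6,6-trimethylcyclohex-1-en-1-yl trifluoromethanesulfonate
Product: 5 methyl (4R)-4-(TBS-oxy)-2,6,6-trimethylcyclohex-1-ene-1-carboxylate
Conditions: Pd(OAc)2 (5 mol %), PPh3, CO (1 atm), MeOH, Et3N, DMF, 60 °C
Reagents that add atoms: carbon monoxide, [C-]#[O+]; methanol, CO
Why: Palladium-catalysed alkoxycarbonylation of an enol triflate (oxidative addition, CO insertion, methanolysis) should give the hindered enoate without touching the silyl ether.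

Step 4
Reactants: 5 methyl (4R)-4-(TBS-oxy)-2,6,6-trimethylcyclohex-1-ene-1-carboxylate
Product: 6 [(4R)-4-(TBS-oxy)-2,6,6-trimethylcyclohex-1-en-1-yl]methanol
Conditions: iBu2AlH, CH2Cl2, −78 to 0 °C
Reagents that add atoms: none
Why: Hydride 1,2-reduction of the enoate to the allylic alcohol should occur without conjugate reduction of the tetrasubstituted alkene.

Step 5
Reactants: 6 [(4R)-4-(TBS-oxy)-2,6,6-trimethylcyclohex-1-en-1-yl]methanol
Product: 7 [(1R,4S,6R)-4-(TBS-oxy)-2,2,6-trimethyl-7-oxabicyclo[4.1.0]heptan-1-yl]methanol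
Conditions: Ti(OiPr)4 (20 mol %), D-(−)-diethyl tartrate (24 mol %), tBuOOH, 4 Å MS, CH2Cl2, −20 °C
Reagents that add atoms: tert-butyl hydroperoxide, CC(C)(C)OO
Why: Sharpless asymmetric epoxidation of the primary allylic alcohol; with the D-tartrate ligand the titanium-bound peroxide should be delivered to the alkene face anti to the C4 silyloxy group, setting both oxirane carbons (1R,6R) under reagent control.

Step 6
Reactants: 7 [(1R,4S,6R)-4-(TBS-oxy)-2,2,6-trimethyl-7-oxabicyclo[4.1.0]heptan-1-yl]methanol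
Product: 8 (1S,4S,6R)-4-(TBS-oxy)-2,2,6-trimethyl-7-oxabicyclo[4.1.0]heptane-1-carbaldehyde
Conditions: nPr4N[RuO4] (5 mol %), NMO, 4 Å MS, CH2Cl2, rt
Reagents that add atoms: none
Why: Ley–Griffith oxidation should convert the primary epoxy alcohol into the non-enolisable aldehyde without oxirane opening.

Step 7
Reactants: 9 methyl prop-2-ynoate
Product: 10 methyl (2Z)-2-(hydroxymethyl)-3-iodoprop-2-enoate (iodine cis to the ester)
Conditions: MgI2, CH2O (monomeric, THF solution), CH2Cl2, 0 °C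
Reagents that add atoms: magnesium iodide, [Mg+2].[I-].[I-]; formaldehyde, C=O
Why: Iodide conjugate addition to the propiolate gives a magnesium β-iodoallenolate that is hydroxymethylated at the α-carbon (halo-aldol, β-iodo Morita–Baylis–Hillman-type reaction), and the isomer with iodine cis to the ester is the expected product.

Step 8
Reactants: 10 methyl (2Z)-2-(hydroxymethyl)-3-iodoprop-2-enoate
Product: 11 methyl (2E)-2-(bromomethyl)-3-iodoprop-2-enoate (iodine cis to the ester)
Conditions: CBr4, PPh3, CH2Cl2, 0 °C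
Reagents that add atoms: carbon tetrabromide, BrC(Br)(Br)Br
Why: Appel bromination of the primary allylic alcohol should give the bromide under neutral conditions that leave the iodoalkene geometry intact.

Step 9
Reactants: 11 methyl (2E)-2-(bromomethyl)-3-iodoprop-2-enoate
Product: 12 methyl (2E)-2-[(diethoxyphosphoryl)methyl]-3-iodoprop-2-enoate (iodine cis to the ester)
Conditions: P(OEt)3, neat, 70 °C
Reagents that add atoms: triethyl phosphite, CCOP(OCC)OCC
Why: Michaelis–Arbuzov reaction of the activated allylic bromide should give the allylic phosphonate by displacement at CH2Br, leaving the iodoalkene unchanged.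

Step 10
Reactants: 12 methyl (2E)-2-[(diethoxyphosphoryl)methyl]-3-iodoprop-2-enoate; 8 (1S,4S,6R)-4-(TBS-oxy)-2,2,6-trimethyl-7-oxabicyclo[4.1.0]heptane-1-carbaldehyde
Product: 14 methyl (2Z)-2-{(E)-2-[(1S,4S,6R)-4-(TBS-oxy)-2,2,6-trimethyl-7-oxabicyclo[4.1.0]heptan-1-yl]ethenyl}-3-iodoprop-2-enoate, via lithiated phosphonate 13 (not isolated)
Conditions: LiN(SiMe3)2, THF, −78 °C; then 8, −78 to 0 °C
Reagents that add atoms: none
Why: Horner–Wadsworth–Emmons olefination of the hindered, non-enolisable aldehyde with the allylic phosphonate anion should form the new disubstituted alkene with (E) geometry while the (Z)-iodoacrylate is carried through.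

Step 11
Reactants: 14 methyl (2Z)-2-{(E)-2-[(1S,4S,6R)-4-(TBS-oxy)-2,2,6-trimethyl-7-oxabicyclo[4.1.0]heptan-1-yl]ethenyl}-3-iodoprop-2-enoate
Product: 16 (2Z)-2-{(E)-2-[(1S,4S,6R)-4-(TBS-oxy)-2,2,6-trimethyl-7-oxabicyclo[4.1.0]heptan-1-yl]ethenyl}-3-iodoprop-2-enoic acid, via lithium carboxylate 15 (not isolated)
Conditions: LiOH, THF–MeOH–H2O, 0 °C; then 0.5 M HCl to pH 4, 0 °C
Reagents that add atoms: lithium hydroxide, [Li+].[OH-]
Why: Saponification of the methyl ester and careful acidification should free the acid; there is no α-hydrogen, so the iodoalkene cannot eliminate, and the hindered oxirane resists hydroxide.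

Step 12
Reactants: 4 (4R)-4-(TBS-oxy)-2,6,6-trimethylcyclohex-1-en-1-yl trifluoromethanesulfonate; 17 (2E)-3-methylpent-2-en-4-yn-1-ol
Product: 18 (2E)-5-[(4R)-4-(TBS-oxy)-2,6,6-trimethylcyclohex-1-en-1-yl]-3-methylpent-2-en-4-yn-1-ol
Conditions: Pd(PPh3)4 (5 mol %), CuI (10 mol %), iPr2NH, DMF, rt
Reagents that add atoms: none
Why: Sonogashira coupling of the enol triflate with the terminal alkyne of the (E)-enynol should form the ring–alkyne bond with the enyne geometry untouched.

Step 13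
Reactants: 18 (2E)-5-[(4R)-4-(TBS-oxy)-2,6,6-trimethylcyclohex-1-en-1-yl]-3-methylpent-2-en-4-yn-1-ol
Product: 19 (2E)-5-[(4R)-4-(TBS-oxy)-2,6,6-trimethylcyclohex-1-en-1-yl]-3-methylpent-2-en-4-ynal
Conditions: MnO2, CH2Cl2, rt
Reagents that add atoms: none
Why: Heterogeneous allylic oxidation with MnO2 should give the enynal without touching the silyl ether or isomerising the trisubstituted alkene.

Step 14
Reactants: 20 diiodomethane
Product: 22 tributyl(diiodomethyl)stannane, via diiodomethyllithium 21 (not isolated)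
Conditions: LiN(SiMe3)2, THF–Et2O, −95 °C; then Bu3SnCl, −95 to −78 °C
Reagents that add atoms: tributyltin chloride, CCCC[Sn](Cl)(CCCC)CCCC
Why: Deprotonation of diiodomethane gives the lithium carbenoid, which is trapped by the tin chloride (carbenoid stannylation) to give the gem-diiodide reagent for step 15.

Step 15
Reactants: 19 (2E)-5-[(4R)-4-(TBS-oxy)-2,6,6-trimethylcyclohex-1-en-1-yl]-3-methylpent-2-en-4-ynal; 22 tributyl(diiodomethyl)stannane
Product: 23 tributyl{(1E,3E)-6-[(4R)-4-(TBS-oxy)-2,6,6-trimethylcyclohex-1-en-1-yl]-4-methylhexa-1,3-dien-5-yn-1-yl}stannane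
Conditions: CrCl2, DMF–THF, rt, dark
Reagents that add atoms: none
Why: Takai–Hodgson stannyl-olefination: the geminal dichromium species formed from 22 adds to the aldehyde and eliminates to the (E)-alkenylstannane, the E geometry following from anti elimination of the preferred adduct.

Step 16
Reactants: 17 (2E)-3-methylpent-2-en-4-yn-1-ol
Product: 24 (2E,4E)-3-methyl-5-(4,4,5,5-tetramethyl-1,3,2-dioxaborolan-2-yl)penta-2,4-dien-1-ol
Conditions: CuCl (5 mol %), Xantphos (5 mol %), NaOtBu (10 mol %), B2pin2, MeOH, THF, rt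
Reagents that add atoms: bis(pinacolato)diboron, CC1(C)OB(OC1(C)C)B1OC(C)(C)C(C)(C)O1
Why: Copper-catalysed protoboration (syn borylcupration of the terminal alkyne, then protonation by methanol) should place boron on the terminal carbon and give the (E)-alkenylboronate with the free hydroxyl tolerated.

Step 17
Reactants: 24 (2E,4E)-3-methyl-5-(pinacolboryl)penta-2,4-dien-1-ol
Product: 25 (2E,4E)-3-methyl-5-(4,4,5,5-tetramethyl-1,3,2-dioxaborolan-2-yl)penta-2,4-dienal
Conditions: MnO2, CH2Cl2, rt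
Reagents that add atoms: none
Why: Allylic oxidation with MnO2 should give the dienal; alkenyl pinacol boronates are stable to this oxidant.

Step 18
Reactants: 25 (2E,4E)-3-methyl-5-(pinacolboryl)penta-2,4-dienal
Product: 26 2-[(1E,3E,5E)-6-iodo-3-methylhexa-1,3,5-trien-1-yl]-4,4,5,5-tetramethyl-1,3,2-dioxaborolane
Conditions: CrCl2, CHI3, THF–dioxane, 0 °C to rt
Reagents that add atoms: iodoform, IC(I)I
Why: Takai iodo-olefination should homologate the enal to the (E)-alkenyl iodide; the pinacol boronate is inert to chromium dichloride.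

Step 19
Reactants: 23 tributyl{(1E,3E)-6-[(4R)-4-(TBS-oxy)-2,6,6-trimethylcyclohex-1-en-1-yl]-4-methylhexa-1,3-dien-5-yn-1-yl}stannane; 26 2-[(1E,3E,5E)-6-iodo-3-methylhexa-1,3,5-trien-1-yl]-4,4,5,5-tetramethyl-1,3,2-dioxaborolane
Product: 27 2-{(1E,3E,5E,7E,9E)-12-[(4R)-4-(TBS-oxy)-2,6,6-trimethylcyclohex-1-en-1-yl]-3,10-dimethyldodeca-1,3,5,7,9-pentaen-11-yn-1-yl}-4,4,5,5-tetramethyl-1,3,2-dioxaborolane
Conditions: Pd2(dba)3 (5 mol %), AsPh3 (20 mol %), NMP, rt, dark
Reagents that add atoms: none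
Why: Base-free Stille coupling should form the C10–C11 bond with retention at both alkenes, and the pinacol boronate is not transmetalated in the absence of base.

Step 20
Reactants: 16 (2Z)-2-{(E)-2-[(1S,4S,6R)-4-(TBS-oxy)-2,2,6-trimethyl-7-oxabicyclo[4.1.0]heptan-1-yl]ethenyl}-3-iodoprop-2-enoic acid; 27 the pentaenyl pinacol boronate
Product: 28 (1E,3E,5E,7E,9E)-12-[(4R)-4-(TBS-oxy)-2,6,6-trimethylcyclohex-1-en-1-yl]-3,10-dimethyldodeca-1,3,5,7,9-pentaen-11-yn-1-yl (2Z)-2-{(E)-2-[(1S,4S,6R)-4-(TBS-oxy)-2,2,6-trimethyl-7-oxabicyclo[4.1.0]heptan-1-yl]ethenyl}-3-iodoprop-2-enoate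
Conditions: CuBr·SMe2 (20 mol %), DMAP (40 mol %), 4 Å MS, dry air, CH2Cl2, rt, dark
Reagents that add atoms: none
Why: Chan–Lam-type copper-catalysed oxidative C–O coupling of the carboxylic acid with the alkenylboronate should transfer the alkenyl group with retention to give the (E)-enol ester, the vinyl iodide being inert to copper at room temperature.

Step 21
Reactants: 28 the (E)-enol ester of the (Z)-iodo-dienoic acid
Product: 29 (5Z)-3-{(E)-2-[(1S,4S,6R)-4-(TBS-oxy)-2,2,6-trimethyl-7-oxabicyclo[4.1.0]heptan-1-yl]ethenyl}-5-{(2E,4E,6E,8E)-11-[(4R)-4-(TBS-oxy)-2,6,6-trimethylcyclohex-1-en-1-yl]-2,9-dimethylundeca-2,4,6,8-tetraen-10-yn-1-ylidene}furan-2(5H)-one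
Conditions: Pd(OAc)2 (10 mol %), P(2-furyl)3 (30 mol %), Ag2CO3 (1.5 equiv), MeCN–THF, 45 °C, dark
Reagents that add atoms: none
Why: Proposed new method: zerovalent palladium adds oxidatively to the C4–I bond, silver removes iodide, the cationic alkenylpalladium inserts the tethered enol-ester alkene syn (C4 to C5, palladium to C6 as a π-allyl), and syn β-hydride elimination of the single C5 hydrogen gives the ylidene lactone while carbonate returns zerovalent palladium. The closest known reaction types are the intramolecular Mizoroki–Heck 5-exo cyclisation of alkenyl iodides and the intermolecular Heck vinylation of enol esters and of 1,3-dienes at the diene terminus. The five-membered lactone closes in the 5-exo-trig mode through the less populated s-trans ester rotamer. No stereocentre is formed; the new stereo-element is the C5=C6 geometry, which syn insertion followed by syn elimination translates from the (E)-enol ester into the (Z)-ylidene (O1 cis to C7), also the thermodynamically preferred isomer. The step needs 5-exo over 6-endo insertion, which the short ester tether, the preference of cationic palladium for the oxygen-bearing alkene carbon and the allyl stabilisation at C6 secure, and β-hydride over β-acyloxy elimination, which the silver-mediated cationic manifold favours; a ring-opened palladium carboxylate, if formed, can re-close by oxypalladation to the same intermediate. The hindered tetrasubstituted vinyl oxirane and the silyl ethers should survive these mild, non-acidic conditions.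

Step 22
Reactants: 29 the bis-TBS ether of the target
Product: 30 (5Z)-3-{(E)-2-[(1S,4S,6R)-4-hydroxy-2,2,6-trimethyl-7-oxabicyclo[4.1.0]heptan-1-yl]ethenyl}-5-{(2E,4E,6E,8E)-11-[(4R)-4-hydroxy-2,6,6-trimethylcyclohex-1-en-1-yl]-2,9-dimethylundeca-2,4,6,8-tetraen-10-yn-1-ylidene}furan-2(5H)-one (target CNP0180336.1)
Conditions: Bu4NF, AcOH (1:1), THF, 0 °C to rt, dark
Reagents that add atoms: none
Why: Fluoride-mediated desilylation buffered with acetic acid should remove both silyl ethers without opening the ylidene lactone or rearranging the acid-sensitive oxirane.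

**Compound list**

1 | (4R,6R)-4-hydroxy-2,2,6-trimethylcyclohexan-1-one ((4R,6R)-actinol) | CC1(C)C[C@H](O)C[C@@H](C)C1=O | starting material
2 | (4R,6R)-4-{[tert-butyl(dimethyl)silyl]oxy}-2,2,6-trimethylcyclohexan-1-one | CC1(C)C[C@H](O[Si](C)(C)C(C)(C)C)C[C@@H](C)C1=O | intermediate
3 | lithium (4R)-4-{[tert-butyl(dimethyl)silyl]oxy}-2,6,6-trimethylcyclohex-1-en-1-olate | CC1=C([O-])C(C)(C)C[C@H](O[Si](C)(C)C(C)(C)C)C1.[Li+] | intermediate (not isolated)
4 | (4R)-4-{[tert-butyl(dimethyl)silyl]oxy}-2,6,6-trimethylcyclohex-1-en-1-yl trifluoromethanesulfonate | CC1=C(OS(=O)(=O)C(F)(F)F)C(C)(C)C[C@H](O[Si](C)(C)C(C)(C)C)C1 | intermediate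
5 | methyl (4R)-4-{[tert-butyl(dimethyl)silyl]oxy}-2,6,6-trimethylcyclohex-1-ene-1-carboxylate | CC1=C(C(=O)OC)C(C)(C)C[C@H](O[Si](C)(C)C(C)(C)C)C1 | intermediate
6 | [(4R)-4-{[tert-butyl(dimethyl)silyl]oxy}-2,6,6-trimethylcyclohex-1-en-1-yl]methanol | CC1=C(CO)C(C)(C)C[C@H](O[Si](C)(C)C(C)(C)C)C1 | intermediate
7 | [(1R,4S,6R)-4-{[tert-butyl(dimethyl)silyl]oxy}-2,2,6-trimethyl-7-oxabicyclo[4.1.0]heptan-1-yl]methanol | OC[C@@]12O[C@]1(C)C[C@@H](O[Si](C)(C)C(C)(C)C)CC2(C)C | intermediate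
8 | (1S,4S,6R)-4-{[tert-butyl(dimethyl)silyl]oxy}-2,2,6-trimethyl-7-oxabicyclo[4.1.0]heptane-1-carbaldehyde | O=C[C@@]12O[C@]1(C)C[C@@H](O[Si](C)(C)C(C)(C)C)CC2(C)C | intermediate
9 | methyl prop-2-ynoate | C#CC(=O)OC | starting material
10 | methyl (2Z)-2-(hydroxymethyl)-3-iodoprop-2-enoate | I/C=C(/CO)C(=O)OC | intermediate
11 | methyl (2E)-2-(bromomethyl)-3-iodoprop-2-enoate | I/C=C(/CBr)C(=O)OC | intermediate
12 | methyl (2E)-2-[(diethoxyphosphoryl)methyl]-3-iodoprop-2-enoate | I/C=C(/CP(=O)(OCC)OCC)C(=O)OC | intermediate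
13 | lithium salt of the phosphonate carbanion of 12 | I/C=C(/[CH-]P(=O)(OCC)OCC)C(=O)OC.[Li+] | intermediate (not isolated)
14 | methyl (2Z)-2-{(E)-2-[(1S,4S,6R)-4-{[tert-butyl(dimethyl)silyl]oxy}-2,2,6-trimethyl-7-oxabicyclo[4.1.0]heptan-1-yl]ethenyl}-3-iodoprop-2-enoate | I/C=C(/C=C/[C@@]12O[C@]1(C)C[C@@H](O[Si](C)(C)C(C)(C)C)CC2(C)C)C(=O)OC | intermediate
15 | lithium (2Z)-2-{(E)-2-[(1S,4S,6R)-4-{[tert-butyl(dimethyl)silyl]oxy}-2,2,6-trimethyl-7-oxabicyclo[4.1.0]heptan-1-yl]ethenyl}-3-iodoprop-2-enoate | I/C=C(/C=C/[C@@]12O[C@]1(C)C[C@@H](O[Si](C)(C)C(C)(C)C)CC2(C)C)C(=O)[O-].[Li+] | intermediate (not isolated)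
16 | (2Z)-2-{(E)-2-[(1S,4S,6R)-4-{[tert-butyl(dimethyl)silyl]oxy}-2,2,6-trimethyl-7-oxabicyclo[4.1.0]heptan-1-yl]ethenyl}-3-iodoprop-2-enoic acid | I/C=C(/C=C/[C@@]12O[C@]1(C)C[C@@H](O[Si](C)(C)C(C)(C)C)CC2(C)C)C(=O)O | intermediate
17 | (2E)-3-methylpent-2-en-4-yn-1-ol | C#C/C(C)=C/CO | starting material
18 | (2E)-5-[(4R)-4-{[tert-butyl(dimethyl)silyl]oxy}-2,6,6-trimethylcyclohex-1-en-1-yl]-3-methylpent-2-en-4-yn-1-ol | CC1=C(C#C/C(C)=C/CO)C(C)(C)C[C@H](O[Si](C)(C)C(C)(C)C)C1 | intermediate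
19 | (2E)-5-[(4R)-4-{[tert-butyl(dimethyl)silyl]oxy}-2,6,6-trimethylcyclohex-1-en-1-yl]-3-methylpent-2-en-4-ynal | CC1=C(C#C/C(C)=C/C=O)C(C)(C)C[C@H](O[Si](C)(C)C(C)(C)C)C1 | intermediate
20 | diiodomethane | ICI | starting material
21 | diiodomethyllithium | [Li]C(I)I | intermediate (not isolated)
22 | tributyl(diiodomethyl)stannane | CCCC[Sn](CCCC)(CCCC)C(I)I | intermediate
23 | tributyl{(1E,3E)-6-[(4R)-4-{[tert-butyl(dimethyl)silyl]oxy}-2,6,6-trimethylcyclohex-1-en-1-yl]-4-methylhexa-1,3-dien-5-yn-1-yl}stannane | CC1=C(C#C/C(C)=C/C=C/[Sn](CCCC)(CCCC)CCCC)C(C)(C)C[C@H](O[Si](C)(C)C(C)(C)C)C1 | intermediate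
24 | (2E,4E)-3-methyl-5-(4,4,5,5-tetramethyl-1,3,2-dioxaborolan-2-yl)penta-2,4-dien-1-ol | OC/C=C(C)/C=C/B1OC(C)(C)C(C)(C)O1 | intermediate
25 | (2E,4E)-3-methyl-5-(4,4,5,5-tetramethyl-1,3,2-dioxaborolan-2-yl)penta-2,4-dienal | O=C/C=C(C)/C=C/B1OC(C)(C)C(C)(C)O1 | intermediate
26 | 2-[(1E,3E,5E)-6-iodo-3-methylhexa-1,3,5-trien-1-yl]-4,4,5,5-tetramethyl-1,3,2-dioxaborolane | I/C=C/C=C(C)/C=C/B1OC(C)(C)C(C)(C)O1 | intermediate
27 | 2-{(1E,3E,5E,7E,9E)-12-[(4R)-4-{[tert-butyl(dimethyl)silyl]oxy}-2,6,6-trimethylcyclohex-1-en-1-yl]-3,10-dimethyldodeca-1,3,5,7,9-pentaen-11-yn-1-yl}-4,4,5,5-tetramethyl-1,3,2-dioxaborolane | CC1=C(C#C/C(C)=C/C=C/C=C/C=C(C)/C=C/B2OC(C)(C)C(C)(C)O2)C(C)(C)C[C@H](O[Si](C)(C)C(C)(C)C)C1 | intermediate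
28 | (1E,3E,5E,7E,9E)-12-[(4R)-4-{[tert-butyl(dimethyl)silyl]oxy}-2,6,6-trimethylcyclohex-1-en-1-yl]-3,10-dimethyldodeca-1,3,5,7,9-pentaen-11-yn-1-yl (2Z)-2-{(E)-2-[(1S,4S,6R)-4-{[tert-butyl(dimethyl)silyl]oxy}-2,2,6-trimethyl-7-oxabicyclo[4.1.0]heptan-1-yl]ethenyl}-3-iodoprop-2-enoate | CC1=C(C#C/C(C)=C/C=C/C=C/C=C(C)/C=C/OC(=O)C(=C\I)/C=C/[C@@]23O[C@]2(C)C[C@@H](O[Si](C)(C)C(C)(C)C)CC3(C)C)C(C)(C)C[C@H](O[Si](C)(C)C(C)(C)C)C1 | intermediate
29 | (5Z)-3-{(E)-2-[(1S,4S,6R)-4-{[tert-butyl(dimethyl)silyl]oxy}-2,2,6-trimethyl-7-oxabicyclo[4.1.0]heptan-1-yl]ethenyl}-5-{(2E,4E,6E,8E)-11-[(4R)-4-{[tert-butyl(dimethyl)silyl]oxy}-2,6,6-trimethylcyclohex-1-en-1-yl]-2,9-dimethylundeca-2,4,6,8-tetraen-10-yn-1-ylidene}furan-2(5H)-one | CC1=C(C#C/C(C)=C/C=C/C=C/C=C(C)/C=C2C=C(/C=C/[C@@]34O[C@]3(C)C[C@@H](O[Si](C)(C)C(C)(C)C)CC4(C)C)C(=O)O/2)C(C)(C)C[C@H](O[Si](C)(C)C(C)(C)C)C1 | intermediate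
30 | (5Z)-3-{(E)-2-[(1S,4S,6R)-4-hydroxy-2,2,6-trimethyl-7-oxabicyclo[4.1.0]heptan-1-yl]ethenyl}-5-{(2E,4E,6E,8E)-11-[(4R)-4-hydroxy-2,6,6-trimethylcyclohex-1-en-1-yl]-2,9-dimethylundeca-2,4,6,8-tetraen-10-yn-1-ylidene}furan-2(5H)-one | CC1=C(C#C/C(C)=C/C=C/C=C/C=C(C)/C=C2C=C(/C=C/[C@@]34O[C@]3(C)C[C@@H](O)CC4(C)C)C(=O)O/2)C(C)(C)C[C@H](O)C1 | target

**Count and risks**

Total step count: 22. Longest linear sequence: 11 steps (steps 1, 2, 3, 4, 5, 6, 10, 11, 20, 21, 22, from compound 1).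

Steps most likely to fail:

1. Step 21 (proposed new method). The alkylpalladium formed after insertion may lose the acyloxy group instead of hydrogen (ring opening), the allyl-palladium may isomerise and erode the C5=C6 geometry, or palladium hydride may isomerise the polyene. The fallback uses the known palladium/copper Sonogashira coupling with 5-exo-dig lactonisation. It sets out from acid 16 and enynol 17: Pd(PPh3)4, CuI and Et3N should give the (5Z)-ylidenebutenolide allylic alcohol F1 by coupling at C4 and anti addition of the carboxylate across the alkyne. MnO2 should oxidise it to the butenolide enal F2, and CrCl2 with CHI3 should give the (E)-dienyl iodide F3. Base-free Stille coupling of F3 with stannane 23 comes back to the route at compound 29.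

2. Step 20. The long polyenyl boronate may undergo protodeboronation or oxidative homocoupling, and the polyene may be oxidised under divalent copper and air. The fallback makes the union earlier, on the small and robust boronate. It sets out from acid 16 and boronate 24: the same copper-catalysed O-alkenylation should give the dienyl enol ester F4. The palladium ring closure of step 21 then gives the butenolide alcohol F1, which is taken through the enal F2 and the iodide F3 as above. Stille coupling with stannane 23 comes back to the route at compound 29.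

3. Step 22. Fluoride or alkoxide may open or isomerise the ylidene lactone, or traces of acid may rearrange the oxirane to a furanoid oxide, at the last step. The fallback removes the silyl groups before the halves are joined. It sets out from acid 16 and boronate 27: Bu4NF in THF should give the hydroxy acid F5, and camphorsulfonic acid in MeOH, which spares the boronate, should give the hydroxy boronate F6. Copper-catalysed O-alkenylation should give the diol enol ester F7, the secondary alcohols being far less reactive than the carboxylate. The palladium ring closure then comes back to the route at compound 30.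

**Further compounds**

F1 | step 21 | (5Z)-3-{(E)-2-[(1S,4S,6R)-4-{[tert-butyl(dimethyl)silyl]oxy}-2,2,6-trimethyl-7-oxabicyclo[4.1.0]heptan-1-yl]ethenyl}-5-[(2E)-4-hydroxy-2-methylbut-2-en-1-ylidene]furan-2(5H)-one | OC/C=C(C)/C=C1C=C(/C=C/[C@@]23O[C@]2(C)C[C@@H](O[Si](C)(C)C(C)(C)C)CC3(C)C)C(=O)O/1
F2 | step 21 | (2E)-3-methyl-4-[(2Z)-4-{(E)-2-[(1S,4S,6R)-4-{[tert-butyl(dimethyl)silyl]oxy}-2,2,6-trimethyl-7-oxabicyclo[4.1.0]heptan-1-yl]ethenyl}-5-oxofuran-2(5H)-ylidene]but-2-enal | O=C/C=C(C)/C=C1C=C(/C=C/[C@@]23O[C@]2(C)C[C@@H](O[Si](C)(C)C(C)(C)C)CC3(C)C)C(=O)O/1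
F3 | step 21 | (5Z)-3-{(E)-2-[(1S,4S,6R)-4-{[tert-butyl(dimethyl)silyl]oxy}-2,2,6-trimethyl-7-oxabicyclo[4.1.0]heptan-1-yl]ethenyl}-5-[(2E,4E)-5-iodo-2-methylpenta-2,4-dien-1-ylidene]furan-2(5H)-one | I/C=C/C=C(C)/C=C1C=C(/C=C/[C@@]23O[C@]2(C)C[C@@H](O[Si](C)(C)C(C)(C)C)CC3(C)C)C(=O)O/1
F4 | step 20 | (1E,3E)-5-hydroxy-3-methylpenta-1,3-dien-1-yl (2Z)-2-{(E)-2-[(1S,4S,6R)-4-{[tert-butyl(dimethyl)silyl]oxy}-2,2,6-trimethyl-7-oxabicyclo[4.1.0]heptan-1-yl]ethenyl}-3-iodoprop-2-enoate | OC/C=C(C)/C=C/OC(=O)C(=C\I)/C=C/[C@@]12O[C@]1(C)C[C@@H](O[Si](C)(C)C(C)(C)C)CC2(C)C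
F5 | step 22 | (2Z)-2-{(E)-2-[(1S,4S,6R)-4-hydroxy-2,2,6-trimethyl-7-oxabicyclo[4.1.0]heptan-1-yl]ethenyl}-3-iodoprop-2-enoic acid | I/C=C(/C=C/[C@@]12O[C@]1(C)C[C@@H](O)CC2(C)C)C(=O)O
F6 | step 22 | (1R)-3,5,5-trimethyl-4-[(3E,5E,7E,9E,11E)-3,10-dimethyl-12-(4,4,5,5-tetramethyl-1,3,2-dioxaborolan-2-yl)dodeca-3,5,7,9,11-pentaen-1-yn-1-yl]cyclohex-3-en-1-ol | CC1=C(C#C/C(C)=C/C=C/C=C/C=C(C)/C=C/B2OC(C)(C)C(C)(C)O2)C(C)(C)C[C@H](O)C1
F7 | step 22 | (1E,3E,5E,7E,9E)-12-[(4R)-4-hydroxy-2,6,6-trimethylcyclohex-1-en-1-yl]-3,10-dimethyldodeca-1,3,5,7,9-pentaen-11-yn-1-yl (2Z)-2-{(E)-2-[(1S,4S,6R)-4-hydroxy-2,2,6-trimethyl-7-oxabicyclo[4.1.0]heptan-1-yl]ethenyl}-3-iodoprop-2-enoate | CC1=C(C#C/C(C)=C/C=C/C=C/C=C(C)/C=C/OC(=O)C(=C\I)/C=C/[C@@]23O[C@]2(C)C[C@@H](O)CC3(C)C)C(C)(C)C[C@H](O)C1
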